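**Strategy.** Ring atoms are labelled C1 (heptenyl-bearing), C2 (CH2OH-bearing), C3 (carbinol), C4 and C5 (oxirane CH and quaternary carbon) and C6 (ketone). Because the C4–C5 oxirane of the cyclohexenone lies α,β to the C6 carbonyl and the C1=C2 alkene keeps C3 and C6 cis, the ring bond C4–C5 and the oxirane bond C5–O are disconnected together. The precursor is an open-chain Z-dienone with a C4 aldehyde, a C3 silyl ether and a C5 gem-dibromide. Samarium diiodide converts the dibromide into a bromo-enolate that closes the carbocycle by aldol addition and then the epoxide by bromide displacement, C3 setting C4 and C5.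

Key step: step 17

Remark (assumption and labels): aldehyde 6 and bromo ester 19 are taken as purchasable. Side-chain carbons are C7 (CH2), C8 (=CH), C9 (=C(CH3)) and C10 (carboxyl). The carboxyl group is carried as a 2-(trimethylsilyl)ethyl ester and C4 as a silyl-protected primary alcohol, so that the aldehyde is released by oxidation and every protecting group falls to fluoride in one final operation.

**Step 1**
Reactants: 1 but-2-yne-1,4-diol
Product: 2 4-(tert-butyldiphenylsilyloxy)but-2-yn-1-ol
Conditions: TBDPSCl (1 equiv), imidazole, 1 (3 equiv), DMF, 0 °C → rt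
Reagents that add atoms: tert-butyl(chloro)diphenylsilane, CC(C)(C)[Si](Cl)(c1ccccc1)c1ccccc1
Why: Monosilylation (silyl ether formation) of the symmetrical diol used in excess should give mainly the mono-ether, and the tert-butyldiphenylsilyl group is chosen because this primary allylic ether has to outlast the acidic fluoride treatment of step 15.

**Step 2**
Reactants: 3 hept-1-yne
Product: 5 (E)-1-iodohept-1-ene, via (E)-hept-1-enyldiisobutylalane 4 (not isolated)
Conditions: DIBAL-H, hexane, 50 °C; then I2, THF, −50 °C → rt
Reagents that add atoms: iodine, II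
Why: Hydroalumination–iodination, in which syn addition of Al–H across the terminal alkyne and iodinolysis of the C–Al bond with retention fix the E geometry of the heptenyl unit.

**Step 3**
Reactants: 5 (E)-1-iodohept-1-ene; 2 4-(tert-butyldiphenylsilyloxy)but-2-yn-1-ol; 6 (tert-butyldimethylsilyloxy)acetaldehyde
Product: 11 racemic Z-diol (C6–OH and C3–OH free), via (E)-hept-1-enyllithium 7 (not isolated), via (E)-hept-1-enylmagnesium bromide 8 (not isolated), via bromomagnesium butynolate 9 (not isolated), via alkenylmagnesium chelate 10 (not isolated)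
Conditions: 5, t-BuLi (2 equiv), Et2O, −78 °C; MgBr2·OEt2; 2, EtMgBr, THF, 0 °C; combine, THF–toluene, 80 °C; then 6, −78 → 0 °C; aq. NH4Cl
Reagents that add atoms: none
Why: Alkoxide-directed anti-carbomagnesiation of a propargylic alcohol followed by Grignard addition to an aldehyde, in which the alkenyl group of 8 is delivered to the alkyne carbon next to the alkoxide (C1) while magnesium ends on C2 inside the five-membered chelate 10, so that C6 and the carbon that attacks 6 (C3) are cis and the Z-tetrasubstituted C1=C2 alkene is fixed, C3 being formed racemic and set in steps 5 and 6.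

**Step 4**
Reactants: 11 racemic Z-diol
Product: 12 C6 triethylsilyl ether (C3–OH free)
Conditions: TESCl (1.05 equiv), imidazole, CH2Cl2, −78 °C
Reagents that add atoms: chlorotriethylsilane, CC[Si](Cl)(CC)CC
Why: Chemoselective silylation, since the primary allylic C6 hydroxyl reacts at −78 °C much faster than the hindered secondary C3 hydroxyl, and the ether prevents cyclisation of C6–OH onto the cis C3 ketone made next.

**Step 5**
Reactants: 12 C6 triethylsilyl ether
Product: 13 C3 ketone (Z-enone)
Conditions: Dess–Martin periodinane, NaHCO3, CH2Cl2, 0 °C → rt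
Reagents that add atoms: none
Why: Dess–Martin oxidation of the secondary allylic alcohol under buffered conditions removes the uncontrolled C3 centre and leaves the three silyl ethers and the diene untouched.

**Step 6**
Reactants: 13 C3 ketone
Product: 14 (3R)-allylic alcohol
Conditions: (R)-2-methyl-CBS-oxazaborolidine (0.5 equiv), catecholborane, toluene, −78 °C; aqueous work-up
Reagents that add atoms: none
Why: Corey–Bakshi–Shibata reduction, in which the fully substituted alkenyl group acts as the large and CH2OSi as the small ketone substituent, so that the (R)-oxazaborolidine–borane complex should deliver hydride to the face that gives the (R)-carbinol at C3, the only stereocentre carried into the key step.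

**Step 7**
Reactants: 14 (3R)-allylic alcohol
Product: 15 (3R)-C3 tert-butyldimethylsilyl ether
Conditions: TBSOTf, 2,6-lutidine, CH2Cl2, −78 → 0 °C
Reagents that add atoms: tert-butyldimethylsilyl trifluoromethanesulfonate, CC(C)(C)[Si](C)(C)OS(=O)(=O)C(F)(F)F
Why: Silylation with a silyl triflate and a hindered pyridine base protects the hindered secondary C3 alcohol as the ether that later directs the aldol step, without touching the triethylsilyl ether.

**Step 8**
Reactants: 15 (3R)-C3 tert-butyldimethylsilyl ether
Product: 16 (3R)-C6 aldehyde (dienal)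
Conditions: (COCl)2, DMSO, CH2Cl2, −78 → −30 °C; Et3N, −78 → 0 °C
Reagents that add atoms: none
Why: Swern oxidation applied directly to a primary triethylsilyl ether, in which the chlorosulfonium reagent removes only the most labile primary silyl group and the resulting alkoxysulfonium ion collapses to the C6 aldehyde, so that no free C6 alcohol appears next to the other silyl ethers.

**Step 9**
Reactants: 16 (3R)-C6 aldehyde
Product: 17 C6 methyl carbinol (both C6 epimers)
Conditions: MeMgBr, THF, −78 °C
Reagents that add atoms: methylmagnesium bromide, C[Mg]Br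
Why: Grignard 1,2-addition to the hindered dienal gives the C6 carbinol as an epimer mixture that is of no consequence because this centre is oxidised in the next step.

**Step 10**
Reactants: 17 C6 methyl carbinol
Product: 18 (3R)-methyl ketone
Conditions: Dess–Martin periodinane, NaHCO3, CH2Cl2, 0 °C → rt
Reagents that add atoms: none
Why: Dess–Martin oxidation converts the doubly allylic secondary alcohol into the methyl ketone without acid or base that could move the C1=C2 alkene or disturb C3.

**Step 11**
Reactants: 19 ethyl (E)-4-bromo-2-methylbut-2-enoate; 20 2-(trimethylsilyl)ethanol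
Product: 21 2-(trimethylsilyl)ethyl (E)-4-bromo-2-methylbut-2-enoate
Conditions: Ti(OEt)4 (10 mol %), toluene, 100 °C, EtOH distilled off
Reagents that add atoms: none
Why: Titanate-catalysed transesterification driven by removal of ethanol exchanges the ethyl for the silylethyl ester under neutral conditions that leave the allylic bromide and the E alkene alone, so that the acid can later be freed by fluoride instead of by hydrolysis beside the epoxy ketone.

**Step 12**
Reactants: 18 (3R)-methyl ketone; 21 2-(trimethylsilyl)ethyl (E)-4-bromo-2-methylbut-2-enoate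
Product: 23 (3R)-ketone with the complete carbon skeleton, via lithium enolate 22 (not isolated)
Conditions: LDA, THF, −78 °C; then 21, DMPU, −78 → −40 °C
Reagents that add atoms: none
Why: Kinetic enolate alkylation, in which LDA removes a methyl proton (the ketone has no other α-hydrogen) and the lithium enolate 22 displaces the primary allylic bromide of 21 by SN2, installing C7–C10 with the E enoate unchanged.

**Step 13**
Reactants: 23 (3R)-ketone
Product: 25 C5 monobromo ketone (both C5 epimers), via trimethylsilyl enol ether 24 (not isolated)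
Conditions: LiHMDS, TMSCl, THF, −78 °C; then NBS, THF, −78 → 0 °C
Reagents that add atoms: N-bromosuccinimide, O=C1CCC(=O)N1Br
Why: Regiospecific α-bromination through a silyl enol ether, since in-situ silylation of the kinetic C5 enolate gives 24, which N-bromosuccinimide should brominate at C5 only because the diene and the enoate are far less nucleophilic than the enol ether.

**Step 14**
Reactants: 25 C5 monobromo ketone
Product: 27 (3R)-C5 dibromo ketone, via bromo silyl enol ether 26 (not isolated)
Conditions: LiHMDS, TMSCl, THF, −78 °C; then NBS, THF, −78 → 0 °C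
Reagents that add atoms: N-bromosuccinimide, O=C1CCC(=O)N1Br
Why: Second α-bromination through a silyl enol ether, in which the remaining C5–H, now the most acidic proton, is removed at −78 °C with internal silyl chloride quench and the bromo enol ether 26 is brominated to the gem-dibromide under non-basic conditions.

**Step 15**
Reactants: 27 (3R)-C5 dibromo ketone
Product: 28 C4 primary alcohol
Conditions: HF·pyridine, pyridine, THF, 0 °C
Reagents that add atoms: none
Why: Selective desilylation, since pyridine-buffered HF·pyridine cleaves the unhindered primary silyl ether at C4 much faster than the secondary silyl ether, the tert-butyldiphenylsilyl ether or the silylethyl ester, and the acidic medium suppresses silyl migration.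

**Step 16**
Reactants: 28 C4 primary alcohol
Product: 29 (3R)-dibromo keto aldehyde (precursor of the key step)
Conditions: Dess–Martin periodinane, NaHCO3, CH2Cl2, 0 °C; used at once
Reagents that add atoms: none
Why: Dess–Martin oxidation gives the α-silyloxy aldehyde without base, so that C3 is not epimerised, and a reversible six-membered hemiketal between the C4 hydroxyl and the C6 ketone should not interfere because only the open primary alcohol can be oxidised.

**Step 17**
Reactants: 29 (3R)-dibromo keto aldehyde
Product: 32 bis-silyl silylethyl ester of the target (epoxy cyclohexenone), via samarium bromo-enolate 30 (not isolated), via samarium bromo-aldolate 31 (not isolated)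
Conditions: SmI2 (2.05 equiv, 0.1 M in THF, added slowly), THF, −78 °C; then −78 → 0 °C
Reagents that add atoms: none
Why: Two single-electron transfers from SmI2 cleave one C5–Br bond and give the samarium(III) α-bromo enolate 30 regiospecifically and without base, so the C3–H next to the aldehyde is never exposed to deprotonation; C5 then adds to the C4 aldehyde and the samarium aldolate 31 displaces the remaining bromide at C5. The closest known reactions are the Reformatsky-type (reductive) Darzens condensation of α,α-dihalo carbonyl compounds with aldehydes and the samarium-mediated intramolecular Reformatsky cyclisation. The carbocycle closes in a 6-(enolendo)-exo-trig aldol step (both enolate carbons C5 and C6 lie in the new ring, the aldehyde oxygen outside it) and the oxirane in a 3-exo-tet step. C4 is controlled by C3, because C5 should approach the aldehyde anti to the C3–O bond (polar Felkin–Anh arrangement, silyloxy group pseudo-equatorial, carbonyl oxygen pseudo-axial), which places the C4 oxygen cis to the C3 silyloxy group; C5 is controlled by C4, because only the aldolate with oxygen anti-periplanar to bromine can form the cis-fused oxirane and the reversible samarium aldol feeds that isomer. The step needs reduction of the dibromo ketone ahead of the aldehyde and of the product, which the much faster reduction of α-halo ketones and the slow addition of exactly two equivalents at −78 °C should secure, and it needs cyclisation ahead of intermolecular aldol or pinacol coupling, which the Z alkene C1=C2 secures by placing C5 next to C4.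

**Step 18**
Reactants: 32 bis-silyl silylethyl ester of the target
Product: 33 target acid CNP0332048.1
Conditions: TASF, DMF, 0 °C → rt; AcOH quench
Reagents that add atoms: none
Why: Fluoride-mediated global deprotection, in which TASF cleaves both silyl ethers and fragments the 2-(trimethylsilyl)ethyl ester by β-elimination under almost neutral, anhydrous conditions that an epoxy enone should tolerate, so that no hydrolytic step is needed.

**Compound list**

1 | but-2-yne-1,4-diol | OCC#CCO | starting material
2 | 4-[(tert-butyldiphenylsilyl)oxy]but-2-yn-1-ol | OCC#CCO[Si](c1ccccc1)(c1ccccc1)C(C)(C)C | intermediate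
3 | hept-1-yne | C#CCCCCC | starting material
4 | [(E)-hept-1-enyl]bis(2-methylpropyl)alane | CCCCC/C=C/[Al](CC(C)C)CC(C)C | intermediate
5 | (E)-1-iodohept-1-ene | CCCCC/C=C/I | intermediate
6 | [(tert-butyldimethylsilyl)oxy]acetaldehyde | O=CCO[Si](C)(C)C(C)(C)C | starting material
7 | (E)-hept-1-enyllithium | CCCCC/C=C/[Li] | intermediate
8 | (E)-hept-1-enylmagnesium bromide | CCCCC/C=C/[Mg]Br | intermediate
9 | bromomagnesium 4-[(tert-butyldiphenylsilyl)oxy]but-2-yn-1-olate | Br[Mg]OCC#CCO[Si](c1ccccc1)(c1ccccc1)C(C)(C)C | intermediate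
10 | cyclic alkenylmagnesium alkoxide (2,5-dihydro-1,2-oxamagnesole; Mg bonded to the C6 oxygen and to C2, (E)-heptenyl on C1, CH2OTBDPS on C2) | CCCCC/C=C/C1=C(CO[Si](c2ccccc2)(c2ccccc2)C(C)(C)C)[Mg]OC1 | intermediate
11 | rac-(2Z)-5-[(tert-butyldimethylsilyl)oxy]-3-{[(tert-butyldiphenylsilyl)oxy]methyl}-2-[(1E)-hept-1-en-1-yl]pent-2-ene-1,4-diol (C3 racemic) | CCCCC/C=C/C(=C(\CO[Si](c1ccccc1)(c1ccccc1)C(C)(C)C)C(O)CO[Si](C)(C)C(C)(C)C)CO | intermediate
12 | 11 with the primary C6–OH as triethylsilyl ether (C3–OH free, racemic) | CCCCC/C=C/C(=C(\CO[Si](c1ccccc1)(c1ccccc1)C(C)(C)C)C(O)CO[Si](C)(C)C(C)(C)C)CO[Si](CC)(CC)CC | intermediate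
13 | Z-enone, C3 ketone of 12 | CCCCC/C=C/C(=C(\CO[Si](c1ccccc1)(c1ccccc1)C(C)(C)C)C(=O)CO[Si](C)(C)C(C)(C)C)CO[Si](CC)(CC)CC | intermediate
14 | (3R)-allylic alcohol from 13 | CCCCC/C=C/C(=C(\CO[Si](c1ccccc1)(c1ccccc1)C(C)(C)C)[C@@H](O)CO[Si](C)(C)C(C)(C)C)CO[Si](CC)(CC)CC | intermediate
15 | (3R)-C3 tert-butyldimethylsilyl ether (C4–OTBS, C2–CH2OTBDPS, C6–OTES) | CCCCC/C=C/C(=C(\CO[Si](c1ccccc1)(c1ccccc1)C(C)(C)C)[C@@H](O[Si](C)(C)C(C)(C)C)CO[Si](C)(C)C(C)(C)C)CO[Si](CC)(CC)CC | intermediate
16 | (3R)-dienal, C6 aldehyde cis to C3 across C1=C2 | CCCCC/C=C/C(=C(\CO[Si](c1ccccc1)(c1ccccc1)C(C)(C)C)[C@@H](O[Si](C)(C)C(C)(C)C)CO[Si](C)(C)C(C)(C)C)C=O | intermediate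
17 | (3R)-C6 secondary alcohol CH(OH)CH3, both C6 epimers | CCCCC/C=C/C(=C(\CO[Si](c1ccccc1)(c1ccccc1)C(C)(C)C)[C@@H](O[Si](C)(C)C(C)(C)C)CO[Si](C)(C)C(C)(C)C)C(C)O | intermediate
18 | (3R)-methyl ketone, C6(=O)CH3 | CCCCC/C=C/C(=C(\CO[Si](c1ccccc1)(c1ccccc1)C(C)(C)C)[C@@H](O[Si](C)(C)C(C)(C)C)CO[Si](C)(C)C(C)(C)C)C(C)=O | intermediate
19 | ethyl (2E)-4-bromo-2-methylbut-2-enoate | BrC/C=C(\C)C(=O)OCC | starting material
20 | 2-(trimethylsilyl)ethanol | C[Si](C)(C)CCO | starting material
21 | 2-(trimethylsilyl)ethyl (2E)-4-bromo-2-methylbut-2-enoate | BrC/C=C(\C)C(=O)OCC[Si](C)(C)C | intermediate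
22 | lithium enolate of 18 (C6(OLi)=CH2) | CCCCC/C=C/C(=C(\CO[Si](c1ccccc1)(c1ccccc1)C(C)(C)C)[C@@H](O[Si](C)(C)C(C)(C)C)CO[Si](C)(C)C(C)(C)C)C(=C)O[Li] | intermediate
23 | (3R)-ketone with complete skeleton, C6(=O)–C5H2–C7H2–C8H=C9(CH3)–C10 silylethyl ester (E) | CCCCC/C=C/C(=C(\CO[Si](c1ccccc1)(c1ccccc1)C(C)(C)C)[C@@H](O[Si](C)(C)C(C)(C)C)CO[Si](C)(C)C(C)(C)C)C(=O)CC/C=C(\C)C(=O)OCC[Si](C)(C)C | intermediate
24 | trimethylsilyl enol ether of 23 (C6(OSiMe3)=C5H, enol geometry not defined) | CCCCC/C=C/C(=C(\CO[Si](c1ccccc1)(c1ccccc1)C(C)(C)C)[C@@H](O[Si](C)(C)C(C)(C)C)CO[Si](C)(C)C(C)(C)C)C(O[Si](C)(C)C)=CC/C=C(\C)C(=O)OCC[Si](C)(C)C | intermediate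
25 | (3R)-C5 monobromo ketone, both C5 epimers | CCCCC/C=C/C(=C(\CO[Si](c1ccccc1)(c1ccccc1)C(C)(C)C)[C@@H](O[Si](C)(C)C(C)(C)C)CO[Si](C)(C)C(C)(C)C)C(=O)C(Br)C/C=C(\C)C(=O)OCC[Si](C)(C)C | intermediate
26 | C5-bromo trimethylsilyl enol ether of 25 (enol geometry not defined) | CCCCC/C=C/C(=C(\CO[Si](c1ccccc1)(c1ccccc1)C(C)(C)C)[C@@H](O[Si](C)(C)C(C)(C)C)CO[Si](C)(C)C(C)(C)C)C(O[Si](C)(C)C)=C(Br)C/C=C(\C)C(=O)OCC[Si](C)(C)C | intermediate
27 | (3R)-C5,C5-dibromo ketone with C4–OTBS | CCCCC/C=C/C(=C(\CO[Si](c1ccccc1)(c1ccccc1)C(C)(C)C)[C@@H](O[Si](C)(C)C(C)(C)C)CO[Si](C)(C)C(C)(C)C)C(=O)C(Br)(Br)C/C=C(\C)C(=O)OCC[Si](C)(C)C | intermediate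
28 | (3R)-C5,C5-dibromo ketone with free primary C4–OH | CCCCC/C=C/C(=C(\CO[Si](c1ccccc1)(c1ccccc1)C(C)(C)C)[C@@H](O[Si](C)(C)C(C)(C)C)CO)C(=O)C(Br)(Br)C/C=C(\C)C(=O)OCC[Si](C)(C)C | intermediate
29 | key-step precursor: open-chain (3R)-Z-dienone with C4 aldehyde, C3–OTBS, C2–CH2OTBDPS, C5 gem-dibromide and silylethyl (E)-enoate | CCCCC/C=C/C(=C(\CO[Si](c1ccccc1)(c1ccccc1)C(C)(C)C)[C@@H](O[Si](C)(C)C(C)(C)C)C=O)C(=O)C(Br)(Br)C/C=C(\C)C(=O)OCC[Si](C)(C)C | intermediate
30 | samarium(III) α-bromo enolate of 29 (C6–O–SmI2, C5=C6, C5–Br; enolate geometry not defined) | CCCCC/C=C/C(=C(\CO[Si](c1ccccc1)(c1ccccc1)C(C)(C)C)[C@@H](O[Si](C)(C)C(C)(C)C)C=O)C(O[Sm](I)I)=C(Br)C/C=C(\C)C(=O)OCC[Si](C)(C)C | intermediate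
31 | samarium(III) bromo-aldolate: cyclohex-2-enone with C4–O–SmI2 cis to C3–OTBS and anti to C5–Br | CCCCC/C=C/C1=C(CO[Si](c3ccccc3)(c3ccccc3)C(C)(C)C)[C@@H](O[Si](C)(C)C(C)(C)C)[C@@H](O[Sm](I)I)[C@@](Br)(C/C=C(\C)C(=O)OCC[Si](C)(C)C)C1=O | intermediate
32 | key-step product: 2-(trimethylsilyl)ethyl (2E)-4-[(1R,5R,6R)-5-[(tert-butyldimethylsilyl)oxy]-4-{[(tert-butyldiphenylsilyl)oxy]methyl}-3-[(1E)-hept-1-en-1-yl]-2-oxo-7-oxabicyclo[4.1.0]hept-3-en-1-yl]-2-methylbut-2-enoate | CCCCC/C=C/C1=C(CO[Si](c3ccccc3)(c3ccccc3)C(C)(C)C)[C@@H](O[Si](C)(C)C(C)(C)C)[C@H]2O[C@@]2(C/C=C(\C)C(=O)OCC[Si](C)(C)C)C1=O | intermediate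
33 | (2E)-4-[(1R,5R,6R)-3-[(1E)-hept-1-en-1-yl]-5-hydroxy-4-(hydroxymethyl)-2-oxo-7-oxabicyclo[4.1.0]hept-3-en-1-yl]-2-methylbut-2-enoic acid (CNP0332048.1) | CCCCC/C=C/C1=C(CO)[C@@H](O)[C@H]2O[C@@]2(C/C=C(\C)C(=O)O)C1=O | target

**Step count**

Total: 18 steps. Longest linear sequence: 16 steps (steps 1, 3–10 and 12–18, from but-2-yne-1,4-diol).

**Steps most likely to fail**

Step 17. What may go wrong: over-reduction (further electrons removing the second bromine before ring closure or opening the epoxy ketone), ketyl formation at the aldehyde, or low facial selectivity in the aldol addition. Fallback by a classical base-mediated intramolecular Darzens condensation: setting out from monobromo ketone 25, buffered HF·pyridine removes the primary silyl ether to give the hydroxy bromo ketone F1, and Dess–Martin oxidation gives the bromo keto aldehyde F2. LiHMDS in THF at −78 °C then removes the C5 proton (the most acidic C–H, flanked by carbonyl and bromine), so that aldol addition to C4 and displacement of bromide close both rings. The sequence comes back to the route at 32.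

Step 3. What may go wrong: slow addition of the β-substituted alkenyl Grignard reagent to the alkynyl alkoxide, partial loss of E geometry in the reagent on heating, or β-elimination of silanolate from the chelate before the aldehyde is added. Fallback by building the heptenyl chain through olefin metathesis: setting out from 2 (as its alkoxide 9), the directed carbomagnesiation is run with vinylmagnesium chloride, the parent reagent of this reaction, which should add at lower temperature. This gives the vinyl magnesium chelate F3, which is trapped with 6 to give the 2-vinyl diol F4. Cross-metathesis of F4 with hept-1-ene (second-generation Grubbs catalyst, CH2Cl2, 40 °C), in which only the monosubstituted vinyl group can react, should then give the E-heptenyl chain and comes back to the route at 11.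

Step 14. What may go wrong: dehydrobromination of the α-bromo ketone towards the conjugated dienoate, or enolisation away from C5, during the second base treatment. Fallback by a base-free dibromination through a diazo ketone: setting out from ketone 23, detrifluoroacetylative diazo transfer is used. LiHMDS and 2,2,2-trifluoroethyl trifluoroacetate at −78 °C give the α-trifluoroacetyl ketone F5, and methanesulfonyl azide with triethylamine in acetonitrile gives the α-diazo ketone F6. Titration with bromine in CH2Cl2 at −78 °C then replaces dinitrogen by two bromine atoms and comes back to the route at 27.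

**Further compounds**

F1 | step 17 | (3R)-C5 monobromo ketone with free primary C4–OH | CCCCC/C=C/C(=C(\CO[Si](c1ccccc1)(c1ccccc1)C(C)(C)C)[C@@H](O[Si](C)(C)C(C)(C)C)CO)C(=O)C(Br)C/C=C(\C)C(=O)OCC[Si](C)(C)C
F2 | step 17 | (3R)-C5 monobromo keto aldehyde | CCCCC/C=C/C(=C(\CO[Si](c1ccccc1)(c1ccccc1)C(C)(C)C)[C@@H](O[Si](C)(C)C(C)(C)C)C=O)C(=O)C(Br)C/C=C(\C)C(=O)OCC[Si](C)(C)C
F3 | step 3 | vinyl magnesium chelate (analogue of 10 with vinyl on C1) | C=CC1=C(CO[Si](c2ccccc2)(c2ccccc2)C(C)(C)C)[Mg]OC1
F4 | step 3 | racemic 2-vinyl Z-diol (analogue of 11 with vinyl on C1) | C=C/C(=C(\CO[Si](c1ccccc1)(c1ccccc1)C(C)(C)C)C(O)CO[Si](C)(C)C(C)(C)C)CO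
F5 | step 14 | C5-trifluoroacetyl derivative of ketone 23 | CCCCC/C=C/C(=C(\CO[Si](c1ccccc1)(c1ccccc1)C(C)(C)C)[C@@H](O[Si](C)(C)C(C)(C)C)CO[Si](C)(C)C(C)(C)C)C(=O)C(C(=O)C(F)(F)F)C/C=C(\C)C(=O)OCC[Si](C)(C)C
F6 | step 14 | C5-diazo ketone derived from 23 | CCCCC/C=C/C(=C(\CO[Si](c1ccccc1)(c1ccccc1)C(C)(C)C)[C@@H](O[Si](C)(C)C(C)(C)C)CO[Si](C)(C)C(C)(C)C)C(=O)C(=[N+]=[N-])C/C=C(\C)C(=O)OCC[Si](C)(C)C
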